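**Retrosynthetic overview**
1. Target 26 comes from α-hydroxy ketone 25 by chelation-controlled reduction (sets C1'); 25 comes from aryl bromide 18 (Br–Li exchange) and the (S)-lactate Weinreb amide 22 (supplies C2').
2. 18 comes from the 3-hydroxymethyl dihydrobenzofuran 16 (CH2OH to CH3 via tosylate and hydride); 16 arises by acid-mediated closure of the O1–C2 bond of diol 14. This dihydrofuran ring is the only ring made; both benzene rings are bought.
3. 14 comes from the Evans syn-aldol adduct 13 of arylacetyl oxazolidinone 10 and 3,4-dimethoxybenzaldehyde 11: this is the key C2–C3 bond, with C3 fixed by the auxiliary.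
4. 10 comes from arylacetic acid 7, made from 4-bromo-2-methoxyphenol 1 by O-allylation, Claisen rearrangement, MOM protection and oxidative cleavage of the allyl group.

Assumption: the SMILES is taken as definitive, i.e. a trans-(2S,3S) dihydrobenzofuran carrying an erythro-(1R,2S) diol.

**Route**

Step 1
Reactants: 1 4-bromo-2-methoxyphenol; 2 allyl bromide
Product: 3 1-(allyloxy)-4-bromo-2-methoxybenzene
Conditions: K2CO3, acetone, reflux
Reagents that add atoms: none
Why: Williamson ether synthesis (SN2 of the phenoxide on the allylic bromide); no stereocentre is involved.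

Step 2
Reactants: 3 1-(allyloxy)-4-bromo-2-methoxybenzene
Product: 4 2-allyl-4-bromo-6-methoxyphenol
Conditions: N,N-diethylaniline, 200 °C
Reagents that add atoms: none
Why: Aromatic Claisen [3,3]-sigmatropic rearrangement sends the allyl group to the only free ortho position (the other ortho carries OMe, para carries Br) and the dienone tautomerises back to the phenol.

Step 3
Reactants: 4 2-allyl-4-bromo-6-methoxyphenol
Product: 5 1-allyl-5-bromo-3-methoxy-2-(methoxymethoxy)benzene
Conditions: MOMCl, i-Pr2NEt, CH2Cl2, 0 °C → rt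
Reagents that add atoms: chloromethyl methyl ether (MOMCl), COCCl
Why: O-alkylation gives a MOM acetal that survives oxidants, boron enolate chemistry and hydrides, and is later removed by the same acid that closes the ring.

Step 4
Reactants: 5 1-allyl-5-bromo-3-methoxy-2-(methoxymethoxy)benzene
Product: 6 [5-bromo-3-methoxy-2-(methoxymethoxy)phenyl]acetaldehyde
Conditions: OsO4 (2 mol %), NaIO4 (4 equiv), 2,6-lutidine, dioxane/H2O (3:1), rt; used crude
Reagents that add atoms: sodium periodate NaIO4, [Na+].[O-]I(=O)(=O)=O (stoichiometric oxygen source); osmium tetroxide OsO4, O=[Os](=O)(=O)=O (catalytic oxygen carrier)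
Why: Lemieux–Johnson oxidative cleavage (dihydroxylation, then periodate glycol cleavage) cuts only the terminal alkene, and 2,6-lutidine suppresses over-oxidation.

Step 5
Reactants: 6 [5-bromo-3-methoxy-2-(methoxymethoxy)phenyl]acetaldehyde
Product: 7 [5-bromo-3-methoxy-2-(methoxymethoxy)phenyl]acetic acid
Conditions: NaClO2, NaH2PO4, 2-methyl-2-butene, t-BuOH/H2O, 0 °C → rt
Reagents that add atoms: sodium chlorite NaClO2, [Na+].[O-]Cl=O
Why: Pinnick oxidation converts the aldehyde to the acid under buffered conditions, while 2-methyl-2-butene scavenges HOCl so the electron-rich arene and the MOM ether are untouched.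

Step 6
Reactants: 7 [5-bromo-3-methoxy-2-(methoxymethoxy)phenyl]acetic acid; 8 (S)-4-benzyl-1,3-oxazolidin-2-one
Product: 10 (S)-4-benzyl-3-{[5-bromo-3-methoxy-2-(methoxymethoxy)phenyl]acetyl}-1,3-oxazolidin-2-one, via mixed pivalic anhydride 9 (not isolated)
Conditions: PivCl, Et3N, THF, −20 °C; then LiCl, 8, −20 °C → rt
Reagents that add atoms: pivaloyl chloride, CC(C)(C)C(=O)Cl (its atoms stay only in intermediate 9)
Why: N-acylation through a mixed anhydride, in which the LiCl-activated oxazolidinone attacks the unhindered arylacetyl carbonyl; no strong base is used, so the acidic benzylic CH2 is not enolised.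

Step 7
Reactants: 10 (S)-4-benzyl-3-{[5-bromo-3-methoxy-2-(methoxymethoxy)phenyl]acetyl}-1,3-oxazolidin-2-one; 11 3,4-dimethoxybenzaldehyde
Product: 13 (4S)-4-benzyl-3-[(2S,3S)-2-[5-bromo-3-methoxy-2-(methoxymethoxy)phenyl]-3-(3,4-dimethoxyphenyl)-3-hydroxypropanoyl]-1,3-oxazolidin-2-one, via dibutylboron Z-enolate 12 (not isolated)
Conditions: Bu2BOTf, i-Pr2NEt, CH2Cl2, −78 → 0 °C; 11, −78 → 0 °C; then pH 7 buffer, MeOH, 30% H2O2, 0 °C
Reagents that add atoms: dibutylboron triflate Bu2BOTf, CCCCB(CCCC)OS(=O)(=O)C(F)(F)F (its boron stays only in intermediate 12)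
Why: Evans syn-aldol reaction in which the Z-boron enolate reacts through a Zimmerman–Traxler chair with the aldehyde on the face away from the benzyl group, forming the C2–C3 bond and setting the α-aryl centre (future ring C3) and the carbinol centre as (2S,3S).

Step 8
Reactants: 13 the (2S,3S) aldol adduct
Product: 14 (1S,2R)-2-[5-bromo-3-methoxy-2-(methoxymethoxy)phenyl]-1-(3,4-dimethoxyphenyl)propane-1,3-diol
Conditions: LiBH4, MeOH (2 equiv), THF, 0 °C
Reagents that add atoms: none
Why: Reductive cleavage of the imide, in which hydride attacks the lithium-activated exocyclic carbonyl to give the primary alcohol and release the auxiliary; both stereocentres are untouched (the descriptor change is only a priority change).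

Step 9
Reactants: 14 (1S,2R)-2-[5-bromo-3-methoxy-2-(methoxymethoxy)phenyl]-1-(3,4-dimethoxyphenyl)propane-1,3-diol
Product: 16 [(2S,3R)-5-bromo-2-(3,4-dimethoxyphenyl)-7-methoxy-2,3-dihydro-1-benzofuran-3-yl]methanol, via free phenol 15 (not isolated)
Conditions: HCl (1.25 M in MeOH), 45 °C; evaporate; then TsOH·H2O (10 mol %), CH2Cl2, rt
Reagents that add atoms: none
Why: Acid removes the MOM acetal and ionises the 3,4-dimethoxybenzylic alcohol, and the phenol captures the cation reversibly (SN1 cycloetherification) to give the thermodynamically preferred 2,3-trans ring, which is also the retention product, so C2 becomes S while C3 is not touched.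

Step 10
Reactants: 16 [(2S,3R)-5-bromo-2-(3,4-dimethoxyphenyl)-7-methoxy-2,3-dihydro-1-benzofuran-3-yl]methanol
Product: 17 [(2S,3R)-5-bromo-2-(3,4-dimethoxyphenyl)-7-methoxy-2,3-dihydro-1-benzofuran-3-yl]methyl 4-methylbenzenesulfonate
Conditions: TsCl, pyridine, DMAP (cat.), CH2Cl2, 0 °C → rt
Reagents that add atoms: 4-toluenesulfonyl chloride (TsCl), Cc1ccc(cc1)S(=O)(=O)Cl
Why: Sulfonylation of the only free hydroxyl turns the primary alcohol into a leaving group without affecting any stereocentre.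

Step 11
Reactants: 17 the primary tosylate
Product: 18 (2S,3S)-5-bromo-2-(3,4-dimethoxyphenyl)-7-methoxy-3-methyl-2,3-dihydro-1-benzofuran
Conditions: LiEt3BH, THF, 0 °C → rt
Reagents that add atoms: none
Why: SN2 hydride displacement of the primary tosylate gives the 3-methyl group; the aryl bromide is inert at this temperature and C3 keeps its geometry (R becomes S only by priority change).

Step 12
Reactants: 19 ethyl (S)-lactate
Product: 20 ethyl (S)-2-{[tert-butyl(dimethyl)silyl]oxy}propanoate
Conditions: TBSCl, imidazole, DMF, rt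
Reagents that add atoms: tert-butyldimethylsilyl chloride (TBSCl), CC(C)(C)[Si](C)(C)Cl
Why: Imidazole-promoted O-silylation protects the hydroxyl without touching the stereocentre.

Step 13
Reactants: 20 ethyl (S)-2-{[tert-butyl(dimethyl)silyl]oxy}propanoate; 21 N,O-dimethylhydroxylamine hydrochloride
Product: 22 (S)-2-{[tert-butyl(dimethyl)silyl]oxy}-N-methoxy-N-methylpropanamide
Conditions: i-PrMgCl (3 equiv), THF, −20 → 0 °C
Reagents that add atoms: none
Why: Weinreb amide formation by aminolysis of the ester with the magnesium amide generated in the flask; at low temperature the α-silyloxy centre does not epimerise.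

Step 14
Reactants: 18 (2S,3S)-5-bromo-2-(3,4-dimethoxyphenyl)-7-methoxy-3-methyl-2,3-dihydro-1-benzofuran; 22 the Weinreb amide
Product: 24 (2S)-2-{[tert-butyl(dimethyl)silyl]oxy}-1-[(2S,3S)-2-(3,4-dimethoxyphenyl)-7-methoxy-3-methyl-2,3-dihydro-1-benzofuran-5-yl]propan-1-one, via aryllithium 23 (not isolated)
Conditions: n-BuLi, THF, −78 °C; then 22, −78 → −20 °C; sat. aq. NH4Cl
Reagents that add atoms: n-butyllithium, [Li]CCCC (its lithium stays only in intermediate 23)
Why: Bromine–lithium exchange followed by acyl substitution on the Weinreb amide, whose chelated tetrahedral intermediate prevents over-addition and protects the α-centre from epimerisation until the quench.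

Step 15
Reactants: 24 the silyloxy ketone
Product: 25 (2S)-1-[(2S,3S)-2-(3,4-dimethoxyphenyl)-7-methoxy-3-methyl-2,3-dihydro-1-benzofuran-5-yl]-2-hydroxypropan-1-one
Conditions: HF·pyridine, THF/pyridine, 0 °C → rt; used directly
Reagents that add atoms: none
Why: Fluoride-mediated desilylation under mildly acidic, non-enolising conditions frees the α-hydroxyl without epimerisation or ketol shift.

Step 16
Reactants: 25 the α-hydroxy ketone
Product: 26 (1R,2S)-1-[(2S,3S)-2-(3,4-dimethoxyphenyl)-7-methoxy-3-methyl-2,3-dihydro-1-benzofuran-5-yl]propane-1,2-diol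
Conditions: Zn(BH4)2 (ca. 0.15 M in Et2O), Et2O/THF, −20 → 0 °C; aq. NH4Cl
Reagents that add atoms: none
Why: Chelation-controlled (Cram-chelate) reduction in which zinc bridges the carbonyl and α-alkoxide oxygens and hydride enters past the α-hydrogen and not the α-methyl, giving the anti (erythro) diol with the new C1' as R.

**Compound list**
1 | 4-bromo-2-methoxyphenol | COc1cc(Br)ccc1O | starting material
2 | allyl bromide (3-bromoprop-1-ene) | C=CCBr | starting material
3 | 1-(allyloxy)-4-bromo-2-methoxybenzene | C=CCOc1ccc(Br)cc1OC | intermediate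
4 | 2-allyl-4-bromo-6-methoxyphenol | C=CCc1cc(Br)cc(OC)c1O | intermediate
5 | 1-allyl-5-bromo-3-methoxy-2-(methoxymethoxy)benzene | C=CCc1cc(Br)cc(OC)c1OCOC | intermediate
6 | [5-bromo-3-methoxy-2-(methoxymethoxy)phenyl]acetaldehyde | O=CCc1cc(Br)cc(OC)c1OCOC | intermediate
7 | [5-bromo-3-methoxy-2-(methoxymethoxy)phenyl]acetic acid | OC(=O)Cc1cc(Br)cc(OC)c1OCOC | intermediate
8 | (S)-4-benzyl-1,3-oxazolidin-2-one | O=C1OC[C@H](Cc2ccccc2)N1 | starting material
9 | [5-bromo-3-methoxy-2-(methoxymethoxy)phenyl]acetic pivalic anhydride | CC(C)(C)C(=O)OC(=O)Cc1cc(Br)cc(OC)c1OCOC | intermediate (not isolated)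
10 | (S)-4-benzyl-3-{[5-bromo-3-methoxy-2-(methoxymethoxy)phenyl]acetyl}-1,3-oxazolidin-2-one | O=C1OC[C@H](Cc2ccccc2)N1C(=O)Cc1cc(Br)cc(OC)c1OCOC | intermediate
11 | 3,4-dimethoxybenzaldehyde | COc1ccc(C=O)cc1OC | starting material
12 | dibutylboron Z-enolate of 10 | CCCCB(CCCC)O/C(=C\c1cc(Br)cc(OC)c1OCOC)N1C(=O)OC[C@@H]1Cc1ccccc1 | intermediate (not isolated)
13 | (4S)-4-benzyl-3-[(2S,3S)-2-[5-bromo-3-methoxy-2-(methoxymethoxy)phenyl]-3-(3,4-dimethoxyphenyl)-3-hydroxypropanoyl]-1,3-oxazolidin-2-one | COCOc1c(OC)cc(Br)cc1[C@H](C(=O)N1C(=O)OC[C@@H]1Cc1ccccc1)[C@H](O)c1ccc(OC)c(OC)c1 | intermediate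
14 | (1S,2R)-2-[5-bromo-3-methoxy-2-(methoxymethoxy)phenyl]-1-(3,4-dimethoxyphenyl)propane-1,3-diol | COCOc1c(OC)cc(Br)cc1[C@H](CO)[C@H](O)c1ccc(OC)c(OC)c1 | intermediate
15 | 4-bromo-2-[(1S,2R)-1-(3,4-dimethoxyphenyl)-1,3-dihydroxypropan-2-yl]-6-methoxyphenol | COc1cc(Br)cc([C@H](CO)[C@H](O)c2ccc(OC)c(OC)c2)c1O | intermediate (not isolated)
16 | [(2S,3R)-5-bromo-2-(3,4-dimethoxyphenyl)-7-methoxy-2,3-dihydro-1-benzofuran-3-yl]methanol | COc1ccc([C@H]2Oc3c(OC)cc(Br)cc3[C@@H]2CO)cc1OC | intermediate
17 | [(2S,3R)-5-bromo-2-(3,4-dimethoxyphenyl)-7-methoxy-2,3-dihydro-1-benzofuran-3-yl]methyl 4-methylbenzenesulfonate | COc1ccc([C@H]2Oc3c(OC)cc(Br)cc3[C@@H]2COS(=O)(=O)c2ccc(C)cc2)cc1OC | intermediate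
18 | (2S,3S)-5-bromo-2-(3,4-dimethoxyphenyl)-7-methoxy-3-methyl-2,3-dihydro-1-benzofuran | COc1ccc([C@H]2Oc3c(OC)cc(Br)cc3[C@@H]2C)cc1OC | intermediate
19 | ethyl (S)-lactate | CCOC(=O)[C@H](C)O | starting material
20 | ethyl (S)-2-{[tert-butyl(dimethyl)silyl]oxy}propanoate | CCOC(=O)[C@H](C)O[Si](C)(C)C(C)(C)C | intermediate
21 | N,O-dimethylhydroxylamine hydrochloride | CNOC.Cl | starting material
22 | (S)-2-{[tert-butyl(dimethyl)silyl]oxy}-N-methoxy-N-methylpropanamide | CON(C)C(=O)[C@H](C)O[Si](C)(C)C(C)(C)C | intermediate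
23 | [(2S,3S)-2-(3,4-dimethoxyphenyl)-7-methoxy-3-methyl-2,3-dihydro-1-benzofuran-5-yl]lithium | COc1ccc([C@H]2Oc3c(OC)cc([Li])cc3[C@@H]2C)cc1OC | intermediate (not isolated)
24 | (2S)-2-{[tert-butyl(dimethyl)silyl]oxy}-1-[(2S,3S)-2-(3,4-dimethoxyphenyl)-7-methoxy-3-methyl-2,3-dihydro-1-benzofuran-5-yl]propan-1-one | COc1ccc([C@H]2Oc3c(OC)cc(C(=O)[C@H](C)O[Si](C)(C)C(C)(C)C)cc3[C@@H]2C)cc1OC | intermediate
25 | (2S)-1-[(2S,3S)-2-(3,4-dimethoxyphenyl)-7-methoxy-3-methyl-2,3-dihydro-1-benzofuran-5-yl]-2-hydroxypropan-1-one | COc1ccc([C@H]2Oc3c(OC)cc(C(=O)[C@H](C)O)cc3[C@@H]2C)cc1OC | intermediate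
26 | (1R,2S)-1-[(2S,3S)-2-(3,4-dimethoxyphenyl)-7-methoxy-3-methyl-2,3-dihydro-1-benzofuran-5-yl]propane-1,2-diol | COc1ccc([C@H]2Oc3c(OC)cc([C@@H](O)[C@H](C)O)cc3[C@@H]2C)cc1OC | target

**Totals**
Total step count: 16. Longest linear sequence: 14 steps (steps 1–11, then 14–16); steps 12–13 are a two-step side branch.

**Three steps most likely to fail**

Step 7. The arylacetyl imide is ortho-substituted and the aldehyde is electron-rich, so conversion may stall or the adduct may undergo retro-aldol on work-up. The fallback sets out from acid 7 and changes the enolate platform and the auxiliary. DCC/DMAP coupling of 7 with (S)-4-benzyl-1,3-thiazolidine-2-thione gives the N-acyl thiazolidinethione F1. Its chlorotitanium enolate (TiCl4, i-Pr2NEt, N-methyl-2-pyrrolidinone, CH2Cl2, −78 °C, where the aryl MOM ether is expected to survive) adds to aldehyde 11 through the non-chelated chair and gives the same (2S,3S) syn arrangement in the thioimide adduct F2. NaBH4 in THF/EtOH at 0 °C then removes this more labile auxiliary reductively, and the fallback comes back to the route at diol 14.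

Step 9. The cationic closure could give stilbene by elimination, or a cis/trans mixture if equilibration is incomplete. The fallback sets out from diol 14 and replaces the SN1 closure by a stereospecific SN2 closure, coming back at 18 and bypassing steps 9–11. TsCl/pyridine at 0 °C sulfonylates only the primary hydroxyl to give the primary tosylate F3, and LiEt3BH in THF at 0 °C reduces it to the methyl carbinol F4. A Mitsunobu esterification (PPh3, DIAD, 4-nitrobenzoic acid, THF, 0 °C) inverts the benzylic carbinol to give the 4-nitrobenzoate F5, and K2CO3 in MeOH releases the anti alcohol F6. Brief treatment with dilute HCl in MeOH at 0 °C → rt removes the MOM group to give the free phenol F7; any material that already cyclises here is 18 itself. Intramolecular Mitsunobu etherification (PPh3, DIAD, THF, 0 °C) then closes the ring with inversion at the benzylic carbon, which from the anti alcohol gives the trans-(2S,3S) bromide 18.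

Step 16. The diastereoselectivity of the reduction of a free α-hydroxy aryl ketone may be lower than hoped, and 25 can epimerise if it is stored. The fallback sets out from bromide 18 (as aryllithium 23) and silyl ester 20, and creates the carbinol centre in a carbon–carbon bond formation instead of a hydride addition. DIBAL-H in CH2Cl2 at −78 °C reduces 20 to (S)-2-{[tert-butyl(dimethyl)silyl]oxy}propanal F8. Adding F8 to 23 in THF at −78 °C gives, under Felkin–Anh (non-chelation) control by the bulky silyl ether, the anti adduct, the (1R,2S) mono-silyl ether F9; the minor syn isomer is removed by chromatography. TBAF in THF then comes back to the route at target 26.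

**Further compounds**
F1 | step 7 | 1-[(4S)-4-benzyl-2-sulfanylidene-1,3-thiazolidin-3-yl]-2-[5-bromo-3-methoxy-2-(methoxymethoxy)phenyl]ethan-1-one | S=C1SC[C@H](Cc2ccccc2)N1C(=O)Cc1cc(Br)cc(OC)c1OCOC
F2 | step 7 | (2S,3S)-1-[(4S)-4-benzyl-2-sulfanylidene-1,3-thiazolidin-3-yl]-2-[5-bromo-3-methoxy-2-(methoxymethoxy)phenyl]-3-(3,4-dimethoxyphenyl)-3-hydroxypropan-1-one | COCOc1c(OC)cc(Br)cc1[C@H](C(=O)N1C(=S)SC[C@@H]1Cc1ccccc1)[C@H](O)c1ccc(OC)c(OC)c1
F3 | step 9 | (2R,3S)-2-[5-bromo-3-methoxy-2-(methoxymethoxy)phenyl]-3-(3,4-dimethoxyphenyl)-3-hydroxypropyl 4-methylbenzenesulfonate | COCOc1c(OC)cc(Br)cc1[C@H](COS(=O)(=O)c1ccc(C)cc1)[C@H](O)c1ccc(OC)c(OC)c1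
F4 | step 9 | (1S,2S)-2-[5-bromo-3-methoxy-2-(methoxymethoxy)phenyl]-1-(3,4-dimethoxyphenyl)propan-1-ol | COCOc1c(OC)cc(Br)cc1[C@H](C)[C@H](O)c1ccc(OC)c(OC)c1
F5 | step 9 | (1R,2S)-2-[5-bromo-3-methoxy-2-(methoxymethoxy)phenyl]-1-(3,4-dimethoxyphenyl)propyl 4-nitrobenzoate | COCOc1c(OC)cc(Br)cc1[C@H](C)[C@@H](OC(=O)c1ccc(cc1)[N+](=O)[O-])c1ccc(OC)c(OC)c1
F6 | step 9 | (1R,2S)-2-[5-bromo-3-methoxy-2-(methoxymethoxy)phenyl]-1-(3,4-dimethoxyphenyl)propan-1-ol | COCOc1c(OC)cc(Br)cc1[C@H](C)[C@@H](O)c1ccc(OC)c(OC)c1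
F7 | step 9 | 4-bromo-2-[(1R,2S)-1-(3,4-dimethoxyphenyl)-1-hydroxypropan-2-yl]-6-methoxyphenol | COc1cc(Br)cc([C@H](C)[C@@H](O)c2ccc(OC)c(OC)c2)c1O
F8 | step 16 | (S)-2-{[tert-butyl(dimethyl)silyl]oxy}propanal | O=C[C@H](C)O[Si](C)(C)C(C)(C)C
F9 | step 16 | (1R,2S)-2-{[tert-butyl(dimethyl)silyl]oxy}-1-[(2S,3S)-2-(3,4-dimethoxyphenyl)-7-methoxy-3-methyl-2,3-dihydro-1-benzofuran-5-yl]propan-1-ol | COc1ccc([C@H]2Oc3c(OC)cc([C@@H](O)[C@H](C)O[Si](C)(C)C(C)(C)C)cc3[C@@H]2C)cc1OC
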